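**Retrosynthetic overview**

1. The enolised C2–C3(aroyl)–C4 triketone arc of ring A is treated as an opened 4-acyl-5-aryl-isoxazole (isoxazole C3 = core C4, C4 = core C3, C5 = aroyl carbon). N–O cleavage with Mo(CO)6 and hydroxide hydrolysis of the enaminone come last and also free the catechol.
2. Feature on which the plan rests: this arc spans the cis-1,3-diaxial bonds C1–C2 and C5–C4 of the ring B chair (C1, C8, C7, C6, C5, C9). C3–C4 and O–C(aryl) are therefore cut together, back to a nitrile oxide carbon C4 on C5 and an aryl ynone C2(=O)–C3≡C–Ar on C1.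
3. The dipole is raised from an aldoxime on a fully substituted C5 that already carries its geranyl group. A nitromethyl group on a C5–H centre β to the C9 ketone would lose nitrous acid under the amine base needed to dehydrate it, and the enolisation needed to epimerise C5 is the same event. No bridgehead alkylation is needed after ring closure.
4. Ring B comes from (S)-4-prenylcyclohex-2-enone (enamine-catalysed Michael addition, aldol condensation; sets C7). Two cuprate methylations build C8. At C5 and then at C1 the geranyl group goes in first and the one-carbon arm (formaldehyde, then the arylpropynal) last, axially and trans to the C7 prenyl, which leaves both arms cis-diaxial.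
5. Ring order: ring B (step 6), then ring A together with the isoxazole (step 15).

Key step: step 15

Remark: locants C1–C9 are those of the bicyclo[3.3.1]nonane core and are kept for the ring B intermediates; the target is drawn as its C4-enol tautomer; geranyl = (2E)-3,7-dimethylocta-2,6-dien-1-yl, prenyl = 3-methylbut-2-en-1-yl, TBS = tert-butyldimethylsilyl, TES = triethylsilyl.

**Route**

Step 1
Reactants: 1 3,4-dihydroxybenzaldehyde
Product: 2 3,4-bis(tert-butyldimethylsilyloxy)benzaldehyde
Conditions: TBSCl (2.4 equiv), imidazole (5 equiv), DMF, rt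
Reagents that add atoms: tert-butyldimethylsilyl chloride, CC(C)(C)[Si](C)(C)Cl
Why: Imidazole-promoted silylation of both phenols gives a catechol protection that should survive organolithium, oxidation and cycloaddition conditions and is removed by hydroxide in the last step.

Step 2
Reactants: 2 3,4-bis(tert-butyldimethylsilyloxy)benzaldehyde
Product: 3 4-(2,2-dibromoethenyl)-1,2-bis(tert-butyldimethylsilyloxy)benzene
Conditions: CBr4 (2 equiv), PPh3 (4 equiv), CH2Cl2, 0 °C
Reagents that add atoms: carbon tetrabromide, BrC(Br)(Br)Br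
Why: Wittig-type dibromo-olefination of the aldehyde (first stage of the Corey–Fuchs sequence) is reliable for electron-rich benzaldehydes and leaves aryl silyl ethers alone.

Step 3
Reactants: 3 4-(2,2-dibromoethenyl)-1,2-bis(tert-butyldimethylsilyloxy)benzene
Product: 5 3-[3,4-bis(tert-butyldimethylsilyloxy)phenyl]prop-2-ynal, via lithium arylacetylide 4 (not isolated)
Conditions: n-BuLi (2.1 equiv), THF, −78 °C; DMF, −78 → 0 °C; inverse quench into aq. KH2PO4
Reagents that add atoms: N,N-dimethylformamide, CN(C)C=O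
Why: Bromine–lithium exchange and rearrangement of the carbenoid (second stage of the Corey–Fuchs sequence) give the lithium acetylide, which is formylated by DMF; the buffered inverse quench should keep the liberated dimethylamine from adding to the ynal.

Step 4
Reactants: 6 2-methylbut-3-en-2-ol; 7 ethyl vinyl ether
Product: 9 5-methylhex-4-enal, via 3-methyl-3-(vinyloxy)but-1-ene 8 (not isolated)
Conditions: ethyl vinyl ether (excess), H3PO4 (cat.), 150 °C, sealed vessel
Reagents that add atoms: none
Why: Acid-catalysed vinyl ether exchange followed by Claisen rearrangement of the tertiary allyl vinyl ether (Saucy–Marbet reaction) delivers the γ,δ-unsaturated aldehyde with the prenyl terminus in place.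

Step 5
Reactants: 9 5-methylhex-4-enal; 10 methyl vinyl ketone
Product: 11 (S)-2-prenyl-5-oxohexanal
Conditions: (S)-2-[methoxy(diphenyl)methyl]pyrrolidine (5 mol %), ethyl 3,4-dihydroxybenzoate (20 mol %), neat, 4 °C
Reagents that add atoms: none
Why: Enamine-catalysed Michael addition of an α-unbranched aldehyde to a vinyl ketone; the diphenylmethoxymethyl arm of the (S)-pyrrolidine shields one face of the E-enamine, so the enone should add to the Si face of the α-carbon and set the later C7 centre as drawn.

Step 6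
Reactants: 11 (S)-2-prenyl-5-oxohexanal
Product: 13 (S)-4-prenylcyclohex-2-en-1-one, via hydroxy ketone 12 (not isolated)
Conditions: KOH (0.1 M aq.), n-Bu4NOH (cat.), Et2O/THF, reflux
Reagents that add atoms: none
Why: Intramolecular aldol condensation of the methyl ketone onto the aldehyde closes ring B; dilute two-phase hydroxide is chosen so that ring closure should outrun enolisation of the α-branched aldehyde.

Step 7
Reactants: 13 (S)-4-prenylcyclohex-2-en-1-one
Product: 14 trimethyl{[(3S,4S)-3-methyl-4-prenylcyclohex-1-en-1-yl]oxy}silane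
Conditions: Me2CuLi (1.3 equiv), TMSCl (2 equiv), THF, −78 °C; Et3N, aq. NaHCO3
Reagents that add atoms: lithium dimethylcuprate, [Li+].C[Cu-]C; chlorotrimethylsilane, C[Si](C)(C)Cl
Why: Silyl-chloride-accelerated cuprate conjugate addition places the first C8 methyl anti to the neighbouring prenyl group and traps the enolate regiospecifically; the new methyl-bearing centre is planarised in step 8.

Step 8
Reactants: 14 trimethyl{[(3S,4S)-3-methyl-4-prenylcyclohex-1-en-1-yl]oxy}silane
Product: 15 (S)-3-methyl-4-prenylcyclohex-2-en-1-one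
Conditions: Pd(OAc)2 (1.05 equiv), MeCN, rt
Reagents that add atoms: none
Why: Saegusa–Ito oxidation: the divalent palladium enolate at C1 loses the C8 hydrogen by β-hydride elimination, which regenerates the enone with the C8 methyl in place and leaves the γ-stereocentre C7 untouched.

Step 9
Reactants: 15 (S)-3-methyl-4-prenylcyclohex-2-en-1-one; 16 geranyl bromide
Product: 18 (4R,6RS)-6-geranyl-3-methyl-4-prenylcyclohex-2-en-1-one, via lithium dienolate 17 (not isolated)
Conditions: LiN(i-Pr)2 (1.1 equiv), THF, −78 °C; geranyl bromide, HMPA, −78 → −20 °C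
Reagents that add atoms: none
Why: Kinetic α′-deprotonation of the enone gives the cross-conjugated dienolate, which is alkylated at C5 by the allylic bromide (SN2 enolate alkylation); the C5 epimer mixture is of no consequence because C5 is planarised again in step 10.

Step 10
Reactants: 18 (4R,6RS)-6-geranyl-3-methyl-4-prenylcyclohex-2-en-1-one
Product: 21 (4R,6S)-6-geranyl-3-methyl-4-prenyl-6-[(triethylsilyloxy)methyl]cyclohex-2-en-1-one, via lithium dienolate 19 (not isolated), via lithium alkoxide 20 (not isolated)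
Conditions: LiN(i-Pr)2 (1.2 equiv), THF, −78 °C; CH2O (gas from cracked paraformaldehyde), −78 → −40 °C; TESCl (1.5 equiv), −40 → 0 °C
Reagents that add atoms: formaldehyde, C=O; chlorotriethylsilane, CC[Si](Cl)(CC)CC
Why: Aldol addition of the tetrasubstituted α′-dienolate to monomeric formaldehyde with in situ O-silylation makes C5 quaternary; the small electrophile should enter on the face anti to the C7 prenyl group (1,3-related, pushed out of plane by A(1,2) strain with the C8 methyl), which puts the one-carbon arm trans and the geranyl group cis to prenyl, and the minor epimer is removed by chromatography.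

Step 11
Reactants: 21 (4R,6S)-6-geranyl-3-methyl-4-prenyl-6-[(triethylsilyloxy)methyl]cyclohex-2-en-1-one; 16 geranyl bromide
Product: 23 (2S,4R,6RS)-2,6-digeranyl-5,5-dimethyl-4-prenyl-2-[(triethylsilyloxy)methyl]cyclohexan-1-one, via lithium enolate 22 (not isolated)
Conditions: Me2CuLi (2 equiv), Et2O, −20 → 0 °C; then THF/HMPA, geranyl bromide, 0 °C → rt
Reagents that add atoms: lithium dimethylcuprate, [Li+].C[Cu-]C
Why: Cuprate conjugate addition to the β-methyl enone completes the C8 gem-dimethyl group and gives the regiodefined C1 enolate, which is C-alkylated by the allylic bromide once HMPA is added (conjugate addition–enolate alkylation); the C1 configuration is irrelevant because C1 is enolised in step 12.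

Step 12
Reactants: 23 (2S,4R,6RS)-2,6-digeranyl-5,5-dimethyl-4-prenyl-2-[(triethylsilyloxy)methyl]cyclohexan-1-one; 5 3-[3,4-bis(tert-butyldimethylsilyloxy)phenyl]prop-2-ynal
Product: 26 (2R,4R,6S)-2-{3-[3,4-bis(tert-butyldimethylsilyloxy)phenyl]-1-hydroxyprop-2-yn-1-yl}-2,6-digeranyl-6-(hydroxymethyl)-3,3-dimethyl-4-prenylcyclohexan-1-one (carbinol epimers), via lithium enolate 24 (not isolated), via triethylsilyl-protected aldol 25 (not isolated)
Conditions: LiN(i-Pr)2 (1.2 equiv), THF, 0 °C; 5, −78 °C; then 1 M aq. HCl, MeOH/THF, −78 → 0 °C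
Reagents that add atoms: none
Why: Only C1 carries an α-hydrogen, so a single enolate forms, and its aldol addition to the slim, non-enolisable ynal should occur axially on the face trans to the equatorial C7 prenyl (the other face is blocked by the axial C8 methyl), which makes C1 quaternary with the C1–C2 bond cis-diaxial to the C5 arm; the cold acid quench forestalls retro-aldol cleavage and removes the primary TES ether while the aryl TBS ethers persist.

Step 13
Reactants: 26 the diol of step 12
Product: 27 (2R,4R,6S)-2-{3-[3,4-bis(tert-butyldimethylsilyloxy)phenyl]prop-2-ynoyl}-6-formyl-2,6-digeranyl-3,3-dimethyl-4-prenylcyclohexan-1-one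
Conditions: Dess–Martin periodinane (3 equiv), NaHCO3, CH2Cl2, 0 °C → rt
Reagents that add atoms: none
Why: Dess–Martin oxidation converts the neopentyl primary alcohol to the aldehyde and the propargylic alcohol to the ynone in one operation; C1 and C5 are quaternary, so the new 1,3-dicarbonyl arrays cannot enolise, epimerise or close to a pyranone.

Step 14
Reactants: 27 the formyl ynone of step 13
Product: 28 (2R,4R,6S)-2-{3-[3,4-bis(tert-butyldimethylsilyloxy)phenyl]prop-2-ynoyl}-2,6-digeranyl-6-[(E)-(hydroxyimino)methyl]-3,3-dimethyl-4-prenylcyclohexan-1-one (key-step precursor)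
Conditions: NH2OH·HCl (1.05 equiv), NaOAc (1.1 equiv), MeOH/THF, 0 °C
Reagents that add atoms: hydroxylamine hydrochloride, Cl.NO
Why: Oxime formation at the aldehyde under buffered conditions should be much faster than conjugate addition to the donor-substituted aryl ynone, whose carbonyl is attached to a quaternary carbon, or condensation at the doubly flanked C9 ketone.

Step 15
Reactants: 28 the oxime ynone of step 14
Product: 30 isoxazole-fused (1S,5S,7R)-1,5-digeranyl-8,8-dimethyl-7-prenylbicyclo[3.3.1]nonane-2,9-dione (the C3–C4 bond is shared with the isoxazole, N on C4, O on the ring carbon that carries the 3,4-bis(tert-butyldimethylsilyloxy)phenyl group), via nitrile oxide 29 (not isolated)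
Conditions: PhI(OAc)2 (1.1 equiv), CF3CO2H (cat.), MeOH, 0 °C → rt, 0.01 M
Reagents that add atoms: none
Why: PhI(OAc)2 exchanges an acetate for the oxime oxygen at trivalent iodine and collapses with loss of iodobenzene and acetic acid to the nitrile oxide 29, which adds in a concerted, asynchronous [3+2] fashion across the C3≡C(aryl) bond of the ynone. The closest known reaction type is the intramolecular cycloaddition of oxime-derived nitrile oxides to tethered alkynes, which gives isoxazoles fused through their C3–C4 bond to a new five- or six-membered carbocycle. Ring A (C1, C2, C3, C4, C5, C9) closes 6-exo-dig by bonding of the dipole carbon C4 to the ynone α-carbon C3, and the isoxazole closes in the same event through the O–C(aryl) bond, with both alkyne carbons inside it. No stereocentre is formed, since C1 and C5 are already quaternary and only the cis-bridged bicycle can result. The step needs chemoselectivity for the ynone over five trisubstituted alkenes and C4-to-C3 regiochemistry: the ring B chair holds the C5–C4 and C1–C2 bonds 1,3-diaxial, the C1 geranyl and C7 prenyl chains are equatorial and trans to the dipole, the geminal C5 geranyl alkene could only give a four-membered ring, and the four-atom tether fixes the orientation. The hindered, neopentyl-type nitrile oxide should dimerise slowly, which leaves time for the intramolecular addition.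

Step 16
Reactants: 30 the isoxazole of step 15
Product: 31 (1S,5S,7R)-4-amino-3-[3,4-bis(tert-butyldimethylsilyloxy)benzoyl]-1,5-digeranyl-8,8-dimethyl-7-prenylbicyclo[3.3.1]non-3-ene-2,9-dione
Conditions: Mo(CO)6 (1 equiv), MeCN/H2O, 80 °C
Reagents that add atoms: none
Why: Reductive N–O cleavage of the isoxazole by zerovalent molybdenum in wet acetonitrile turns the O-bearing ring carbon into the aroyl carbonyl and C4 into a primary enaminone, under neutral conditions that leave alkenes, ketones and silyl ethers alone.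

Step 17
Reactants: 31 the enaminone of step 16
Product: 32 (1S,5S,7R)-3-(3,4-dihydroxybenzoyl)-1,5-digeranyl-4-hydroxy-8,8-dimethyl-7-prenylbicyclo[3.3.1]non-3-ene-2,9-dione (CNP0178719.1)
Conditions: LiOH (aq., excess), 1,4-dioxane, 90 °C, degassed, argon; then 1 M HCl to pH 3, 0 °C
Reagents that add atoms: water, O
Why: Addition–elimination of hydroxide at C4 of the doubly vinylogous amide releases ammonia and gives the stable enolate of the 2-aroyl-1,3-dione, while the same hydroxide cleaves both aryl silyl ethers; both bridgeheads are quaternary, so nothing can epimerise, and exclusion of oxygen protects the catecholate.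

**Compound list**

1 | 3,4-dihydroxybenzaldehyde | O=Cc1ccc(O)c(O)c1 | starting material
2 | 3,4-bis(tert-butyldimethylsilyloxy)benzaldehyde | O=Cc1ccc(O[Si](C)(C)C(C)(C)C)c(O[Si](C)(C)C(C)(C)C)c1 | intermediate
3 | 4-(2,2-dibromoethenyl)-1,2-bis(tert-butyldimethylsilyloxy)benzene | BrC(Br)=Cc1ccc(O[Si](C)(C)C(C)(C)C)c(O[Si](C)(C)C(C)(C)C)c1 | intermediate
4 | lithium [3,4-bis(tert-butyldimethylsilyloxy)phenyl]acetylide | [Li+].[C-]#Cc1ccc(O[Si](C)(C)C(C)(C)C)c(O[Si](C)(C)C(C)(C)C)c1 | intermediate
5 | 3-[3,4-bis(tert-butyldimethylsilyloxy)phenyl]prop-2-ynal | O=CC#Cc1ccc(O[Si](C)(C)C(C)(C)C)c(O[Si](C)(C)C(C)(C)C)c1 | intermediate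
6 | 2-methylbut-3-en-2-ol | CC(C)(O)C=C | starting material
7 | ethyl vinyl ether | CCOC=C | starting material
8 | 3-methyl-3-(vinyloxy)but-1-ene | C=COC(C)(C)C=C | intermediate
9 | 5-methylhex-4-enal | CC(C)=CCCC=O | intermediate
10 | methyl vinyl ketone (but-3-en-2-one) | CC(=O)C=C | starting material
11 | (S)-2-prenyl-5-oxohexanal | O=C[C@H](CC=C(C)C)CCC(C)=O | intermediate
12 | (4S)-3-hydroxy-4-prenylcyclohexan-1-one (carbinol epimers) | O=C1CC(O)[C@H](CC=C(C)C)CC1 | intermediate
13 | (S)-4-prenylcyclohex-2-en-1-one | O=C1C=C[C@H](CC=C(C)C)CC1 | intermediate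
14 | trimethyl{[(3S,4S)-3-methyl-4-prenylcyclohex-1-en-1-yl]oxy}silane (methyl trans to prenyl) | C[Si](C)(C)OC1=C[C@@H](C)[C@H](CC=C(C)C)CC1 | intermediate
15 | (S)-3-methyl-4-prenylcyclohex-2-en-1-one | O=C1C=C(C)[C@H](CC=C(C)C)CC1 | intermediate
16 | geranyl bromide | CC(C)=CCC/C(C)=C/CBr | starting material
17 | lithium (R)-3-methyl-4-prenylcyclohexa-1,5-dien-1-olate (cross-conjugated dienolate of 15) | [Li+].[O-]C1=CC[C@@H](CC=C(C)C)C(C)=C1 | intermediate
18 | (4R,6RS)-6-geranyl-3-methyl-4-prenylcyclohex-2-en-1-one | CC(C)=CCC/C(C)=C/CC1C[C@@H](CC=C(C)C)C(C)=CC1=O | intermediate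
19 | lithium dienolate of 18 (C5=C9 enolate, C7 R) | CC(C)=CCC/C(C)=C/CC1=C([O-])C=C(C)[C@H](CC=C(C)C)C1.[Li+] | intermediate
20 | lithium alkoxide of (4R,6S)-6-geranyl-6-(hydroxymethyl)-3-methyl-4-prenylcyclohex-2-en-1-one (CH2O arm trans to prenyl) | CC(C)=CCC/C(C)=C/C[C@@]1(C[O-])C[C@@H](CC=C(C)C)C(C)=CC1=O.[Li+] | intermediate
21 | (4R,6S)-6-geranyl-3-methyl-4-prenyl-6-[(triethylsilyloxy)methyl]cyclohex-2-en-1-one | CC(C)=CCC/C(C)=C/C[C@@]1(CO[Si](CC)(CC)CC)C[C@@H](CC=C(C)C)C(C)=CC1=O | intermediate
22 | lithium enolate (C1=C9) of (2S,4R)-2-geranyl-5,5-dimethyl-4-prenyl-2-[(triethylsilyloxy)methyl]cyclohexan-1-one | CC(C)=CCC/C(C)=C/C[C@@]1(CO[Si](CC)(CC)CC)C[C@@H](CC=C(C)C)C(C)(C)C=C1[O-].[Li+] | intermediate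
23 | (2S,4R,6RS)-2,6-digeranyl-5,5-dimethyl-4-prenyl-2-[(triethylsilyloxy)methyl]cyclohexan-1-one | CC(C)=CCC/C(C)=C/C[C@@]1(CO[Si](CC)(CC)CC)C[C@@H](CC=C(C)C)C(C)(C)C(C/C=C(\C)CCC=C(C)C)C1=O | intermediate
24 | lithium enolate (C1=C9) of 23 | CC(C)=CCC/C(C)=C/C[C@@]1(CO[Si](CC)(CC)CC)C[C@@H](CC=C(C)C)C(C)(C)C(C/C=C(\C)CCC=C(C)C)=C1[O-].[Li+] | intermediate
25 | (2R,4R,6S)-2-{3-[3,4-bis(tert-butyldimethylsilyloxy)phenyl]-1-hydroxyprop-2-yn-1-yl}-2,6-digeranyl-3,3-dimethyl-4-prenyl-6-[(triethylsilyloxy)methyl]cyclohexan-1-one (carbinol epimers) | CC(C)=CCC/C(C)=C/C[C@@]1(CO[Si](CC)(CC)CC)C[C@@H](CC=C(C)C)C(C)(C)[C@](C/C=C(\C)CCC=C(C)C)(C(O)C#Cc2ccc(O[Si](C)(C)C(C)(C)C)c(O[Si](C)(C)C(C)(C)C)c2)C1=O | intermediate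
26 | (2R,4R,6S)-2-{3-[3,4-bis(tert-butyldimethylsilyloxy)phenyl]-1-hydroxyprop-2-yn-1-yl}-2,6-digeranyl-6-(hydroxymethyl)-3,3-dimethyl-4-prenylcyclohexan-1-one (carbinol epimers) | CC(C)=CCC/C(C)=C/C[C@@]1(CO)C[C@@H](CC=C(C)C)C(C)(C)[C@](C/C=C(\C)CCC=C(C)C)(C(O)C#Cc2ccc(O[Si](C)(C)C(C)(C)C)c(O[Si](C)(C)C(C)(C)C)c2)C1=O | intermediate
27 | (2R,4R,6S)-2-{3-[3,4-bis(tert-butyldimethylsilyloxy)phenyl]prop-2-ynoyl}-6-formyl-2,6-digeranyl-3,3-dimethyl-4-prenylcyclohexan-1-one | CC(C)=CCC/C(C)=C/C[C@@]1(C=O)C[C@@H](CC=C(C)C)C(C)(C)[C@](C/C=C(\C)CCC=C(C)C)(C(=O)C#Cc2ccc(O[Si](C)(C)C(C)(C)C)c(O[Si](C)(C)C(C)(C)C)c2)C1=O | intermediate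
28 | (2R,4R,6S)-2-{3-[3,4-bis(tert-butyldimethylsilyloxy)phenyl]prop-2-ynoyl}-2,6-digeranyl-6-[(E)-(hydroxyimino)methyl]-3,3-dimethyl-4-prenylcyclohexan-1-one (key-step precursor) | CC(C)=CCC/C(C)=C/C[C@@]1(/C=N/O)C[C@@H](CC=C(C)C)C(C)(C)[C@](C/C=C(\C)CCC=C(C)C)(C(=O)C#Cc2ccc(O[Si](C)(C)C(C)(C)C)c(O[Si](C)(C)C(C)(C)C)c2)C1=O | intermediate
29 | nitrile oxide from 28 (C5–C≡N–O in place of the oxime; configuration as in 28) | CC(C)=CCC/C(C)=C/C[C@@]1(C#[N+][O-])C[C@@H](CC=C(C)C)C(C)(C)[C@](C/C=C(\C)CCC=C(C)C)(C(=O)C#Cc2ccc(O[Si](C)(C)C(C)(C)C)c(O[Si](C)(C)C(C)(C)C)c2)C1=O | intermediate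
30 | isoxazole-fused (1S,5S,7R)-1,5-digeranyl-8,8-dimethyl-7-prenylbicyclo[3.3.1]nonane-2,9-dione, isoxazole on the C3–C4 bond, 3,4-bis(tert-butyldimethylsilyloxy)phenyl on the O-bearing isoxazole carbon (key-step product) | CC(C)=CCC/C(C)=C/C[C@]12C[C@@H](CC=C(C)C)C(C)(C)[C@](C/C=C(\C)CCC=C(C)C)(C(=O)c3c(-c4ccc(O[Si](C)(C)C(C)(C)C)c(O[Si](C)(C)C(C)(C)C)c4)onc31)C2=O | intermediate
31 | (1S,5S,7R)-4-amino-3-[3,4-bis(tert-butyldimethylsilyloxy)benzoyl]-1,5-digeranyl-8,8-dimethyl-7-prenylbicyclo[3.3.1]non-3-ene-2,9-dione | CC(C)=CCC/C(C)=C/C[C@]12C[C@@H](CC=C(C)C)C(C)(C)[C@](C/C=C(\C)CCC=C(C)C)(C(=O)C(C(=O)c3ccc(O[Si](C)(C)C(C)(C)C)c(O[Si](C)(C)C(C)(C)C)c3)=C1N)C2=O | intermediate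
32 | (1S,5S,7R)-3-(3,4-dihydroxybenzoyl)-1,5-digeranyl-4-hydroxy-8,8-dimethyl-7-prenylbicyclo[3.3.1]non-3-ene-2,9-dione (CNP0178719.1) | CC(C)=CCC/C(C)=C/C[C@]12C[C@@H](CC=C(C)C)C(C)(C)[C@](C/C=C(\C)CCC=C(C)C)(C(=O)C(C(=O)c3ccc(O)c(O)c3)=C1O)C2=O | target

**Step count and risk**

Total step count: 17. Longest linear sequence: 14 steps (steps 4 to 17, from 2-methylbut-3-en-2-ol); the arylpropynal branch (steps 1 to 3) joins at step 12.

Steps most likely to fail:

Step 15. The oxidant may attack the electron-rich trisubstituted alkenes, or the nitrile oxide may be intercepted by methanol or dimerise before the bridged transition state is reached. The fallback forms the same C3–C4 bond by an iodide-triggered aldol closure instead of a cycloaddition and sets out from 27. MgI2 in CH2Cl2 at 0 °C should add iodide to the ynone β-carbon, and the allenolate so formed attacks the C4 aldehyde held cis-diaxial to it, giving the ring A β-iodo enone alcohol F1. Dess–Martin oxidation of the C4 carbinol gives the iodobenzylidene trione F2. Aqueous LiOH in THF then displaces iodide by addition–elimination at the aryl-bearing carbon and removes the aryl silyl ethers, so this path comes back to the route at 32.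

Step 12. Enolisation of the hindered C1–H may be slow, the congested aldolate may revert to its components, or attack may occur on the wrong face. The fallback builds the C1 arm in two bonds and sets out from 23. Enolisation with LiN(i-Pr)2 and addition of formaldehyde gas should give the C1 hydroxymethyl ketone F3, for which a primary aldolate is less prone to retro-aldol cleavage. Dess–Martin oxidation gives the C1 aldehyde F4. Lithium acetylide 4, made from 3 and n-BuLi, is added at −78 °C to the aldehyde, which is far more accessible than the doubly flanked C9 ketone. This comes back to the route at 25, which the acid stage of step 12 converts to 26.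

Step 17. Hydrolysis of the strongly stabilised, hindered enaminone may stall, or the catecholate may degrade oxidatively at 90 °C. The fallback activates nitrogen first and sets out from 31. Boc2O with DMAP in MeCN should give the N-Boc enaminone F5, a vinylogous imide. K2CO3 in MeOH/H2O at room temperature under argon then expels tert-butyl carbamate from C4 and cleaves the aryl silyl ethers, which comes back to the route at 32.

**Further compounds**

F1 | step 15 | 3-{[3,4-bis(tert-butyldimethylsilyloxy)phenyl](iodo)methylidene}-1,5-digeranyl-4-hydroxy-8,8-dimethyl-7-prenylbicyclo[3.3.1]nonane-2,9-dione (core configuration as in 30; C4 carbinol and alkene geometry unassigned) | CC(C)=CCC/C(C)=C/C[C@]12C[C@@H](CC=C(C)C)C(C)(C)[C@](C/C=C(\C)CCC=C(C)C)(C(=O)C(=C(I)c3ccc(O[Si](C)(C)C(C)(C)C)c(O[Si](C)(C)C(C)(C)C)c3)C1O)C2=O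
F2 | step 15 | 3-{[3,4-bis(tert-butyldimethylsilyloxy)phenyl](iodo)methylidene}-1,5-digeranyl-8,8-dimethyl-7-prenylbicyclo[3.3.1]nonane-2,4,9-trione (core configuration as in 30) | CC(C)=CCC/C(C)=C/C[C@]12C[C@@H](CC=C(C)C)C(C)(C)[C@](C/C=C(\C)CCC=C(C)C)(C(=O)C(=C(I)c3ccc(O[Si](C)(C)C(C)(C)C)c(O[Si](C)(C)C(C)(C)C)c3)C1=O)C2=O
F3 | step 12 | 2,6-digeranyl-2-(hydroxymethyl)-3,3-dimethyl-4-prenyl-6-[(triethylsilyloxy)methyl]cyclohexan-1-one (both one-carbon arms cis to each other and trans to prenyl) | CC(C)=CCC/C(C)=C/C[C@@]1(CO[Si](CC)(CC)CC)C[C@@H](CC=C(C)C)C(C)(C)[C@](C/C=C(\C)CCC=C(C)C)(CO)C1=O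
F4 | step 12 | 2-formyl-2,6-digeranyl-3,3-dimethyl-4-prenyl-6-[(triethylsilyloxy)methyl]cyclohexan-1-one (configuration as in F3) | CC(C)=CCC/C(C)=C/C[C@@]1(CO[Si](CC)(CC)CC)C[C@@H](CC=C(C)C)C(C)(C)[C@](C/C=C(\C)CCC=C(C)C)(C=O)C1=O
F5 | step 17 | tert-butyl N-{3-[3,4-bis(tert-butyldimethylsilyloxy)benzoyl]-1,5-digeranyl-8,8-dimethyl-2,9-dioxo-7-prenylbicyclo[3.3.1]non-3-en-4-yl}carbamate (core configuration as in 31) | CC(C)=CCC/C(C)=C/C[C@]12C[C@@H](CC=C(C)C)C(C)(C)[C@](C/C=C(\C)CCC=C(C)C)(C(=O)C(C(=O)c3ccc(O[Si](C)(C)C(C)(C)C)c(O[Si](C)(C)C(C)(C)C)c3)=C1NC(=O)OC(C)(C)C)C2=O
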